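Dusk is charged with half the G of spring on the same J, so if chains begun follow the G charged, the length at the end depends on how much J still stands in chains.

| flask | J | G | remark | time |
|---|---|---|---|---|
| elm | 0.075 M | 2 mol% | run made earlier |  |
| birch | 0.10 M | 2 mol% | run made earlier |  |
| spring | 0.050 M | 2 mol% |  | 10 d |
| dusk | 0.050 M | 1 mol% |  | 10 d |

- elm (time / d: L / %): 0.333: 86.5; 0.833: 86.1; 1.67: 83.3; 2.50: 80.8; 4.00: 77.0; 5.00: 75.8; 6.00: 72.8
- birch (time / d: L / %): 0.333: 90.4; 0.833: 88.8; 1.67: 87.7; 2.50: 85.6; 4.00: 83.1; 5.00: 80.4; 6.00: 78.2

(scatter of a reading: 0.5 percentage points)

- which of the two ends with the longer chains by the average number of monomer units in a chain (chains begun, living or dead) ("neither" if they lie within 10%) (spring / dusk / neither)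
- average number of monomer units in a chain (chains begun, living or dead) at the end, spring
- average number of monomer units in a chain (chains begun, living or dead) at the end, dusk

- the average divides the monomer in chains by the number of chains begun, living and dead together
- the earlier runs do not show the number of chains; that part of a forecast is a guess

The first readings leave 0.0101 M of the charge outside the chains in elm and 0.00960 M in birch, so this gap, which looks like an equilibrium monomer concentration, did not grow with the charge; I take 0.00986 M. L then falls by 0.00181 M/d in elm and 0.00215 M/d in birch.

Two chemists read this differently. The first holds that the drain is a fixed amount per day, whatever the charge, and reckons with the toll, the gap plus the elm drain times the time, 0.0280 M at the end. Length is then the charge less the toll, over the G charged: 22.0 for spring and 44.0 for dusk.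

The second holds that L shrinks by a fixed fraction per day, as in elm, which gives 29.6 and 59.2. Across the elm run, a straight line and such a curve part by 0.3 percentage points at mid-span, against a scatter of 0.5 points, so the elm readings do not tell them apart. I side with the toll: the gap did not grow with the charge, so I expect a loss fed from it to stay steady as well.

The forecast, whose ratio of drains “lies between constant loss” and proportional loss, differs from my figures: dusk at 52, spring at 25.

The flask gives dusk as the longer, 45.0 against 22.7 for spring, and the gap between the two comes from the difference in loading of G. L stands at 44.1% in spring, which puts 0.0279 M outside the chains, close to the toll as reckoned.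

    L + E → J + E, rate k1*[E] as long as [L] is above zero (k = 9.19 /h)
    G → X (k = 0.0788 /h)
    J + G → E + L (k = 66.9 /M/h)
    J + E → L + E, rate k4*[E]*[J] (k = 1040 /M/h)
    J → Q (k = 0.00891 /h)

The toll is a relay of two steps acting together, L going back to J and J going on to Q, and each is a part of the shortening: spring ends at 22.7, but at 51.6 without the loss of L to J and at 42.3 without the loss of J to Q. The proportional view keeps the span of the elm readings, where the two lines lie 0.3 points apart.

A neighbour like spring but charged with 0.020 M of J is reckoned with the same toll, 0.0280 M, which exceeds its charge, so by this estimate its chains empty after 5.60 d. At the end it holds 0.0178% as L, a length of 0.00947.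

The readings were computed with constants of no real substance; the scatter is artificial.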